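**Teal's ceiling.** Teal could not turn its whole charge of substrate into product: among the candidate steps partner enters twice, at intermediate B and at intermediate E, so 0.0147 M of partner pays for 0.00735 M of product, less than the 0.030 M of substrate charged.

the same everywhere: partner 0.0147 M
- ochre: substrate 0.012 M; run made earlier
- teal: substrate 0.030 M; run made earlier
- winter: substrate 0.010 M; time 6.0 d
- dawn: substrate 0.015 M; time 6.0 d
- autumn: substrate 0.020 M; time 6.0 d

| ochre: time / d | ochre: product / % | teal: time / d | teal: product / % |
|---|---|---|---|
| 0.333 | 0 | 0.250 | 0 |
| 0.500 | 0.4 | 0.833 | 2.9 |
| 0.833 | 4.1 | 1.67 | 9.3 |
| 1.67 | 17.1 | 2.50 | 11.9 |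
| 2.50 | 29.8 | 3.00 | 12.9 |
| 4.00 | 40.8 | 4.00 | 13.1 |

(each reading ± 0.5 percentage points)

- candidate steps: substrate <-> intermediate A; substrate -> intermediate B; partner + intermediate B -> intermediate C; intermediate C -> intermediate D; intermediate D -> intermediate E; partner + intermediate E -> product
- "hardly changes" means that all values lie within two and a half points (for a concentration: within two and a half percent of the largest)

* [product] at the end for winter, dawn, autumn, in this order
* how that number moves from the first to the last of them (falls all the way / hardly changes / rises, then falls / falls, then rises / rises all the way)

**Stranded share.** Teal's last two readings, 12.9% and 13.1%, differ by less than the scatter of 0.5 percentage points, so I read a stall at 0.00393 M of product. I assumed partner was teal's limiting reagent, with [partner] down to zero. Partner charged, less two per product, then sits in material captured once and unfinished. Over the substrate charged this came to 22.8%, which I call the stranded share.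

**Freezing it.** I froze that share for the asked flasks, a guess with one run behind it. Final [product] is then partner charged, less the stranded amount, divided by two. This gave 0.00621 M for winter, 0.00564 M for dawn and 0.00507 M for autumn.

**Weak link.** Those numbers assume that 6.0 d is long enough. The same line gives ochre 0.00598 M, but ochre read 0.00490 M at 4.00 d and was still rising. Its last two readings closed the gap at 8.80 × 10⁻⁴ M d⁻¹, and the gap midway between them was 0.00175 M, so I assumed an exponential decay of the gap with a time of 1.98 d. That estimate put ochre's gap at 6.0 d at 3.96 × 10⁻⁴ M. As a rough allowance I took this off winter, the flask with the least substrate, and left dawn and autumn as they stood; winter then stood at 0.00581 M, still above dawn. My row therefore fell at each step.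

**The forecast.** The forecast stood at 0.0056 M, 0.0058 M and 0.005 M, shape rises, then falls: “So the product peaks near 0.012–0.015 M substrate, though the first two values are close.” It parted from my reckoning on the order of winter and dawn.

**The result.** The flasks gave 0.00566 M, 0.00552 M and 0.00494 M: falls all the way.

    substrate ⇌ intermediate A (K = 0.480, k = 0.0350 h⁻¹)
    substrate → intermediate B (k = 0.120 h⁻¹)
    partner + intermediate B → intermediate C (k = 1.90 M⁻¹ h⁻¹)
    intermediate C → intermediate D (k = 0.460 h⁻¹)
    intermediate D → intermediate E (k = 0.190 h⁻¹)
    partner + intermediate E → product (k = 4.80 M⁻¹ h⁻¹)

**Share reused.** On autumn the stranded share of 22.8% gives 0.00507 M against 0.00494 M; intermediate E stood at 23.7% of the substrate charged at 6.00 d, with partner at 0.401% of its charge. On dawn, the second flask, it gives 0.00564 M against 0.00552 M, with intermediate E at 22.0%. On autumn's final [product] the falling level of partner is the largest single effect: in the run with [partner] held at its charge, autumn's final [product] stood at 0.0188 M instead of 0.00494 M.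

The runs were generated by integration from invented constants; the scatter is artificial.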